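**Plan**

- Retrosynthesis: the two esters and the C15 acid are removed first. C9–C11 is then cut, with the side chain added as an alkyllithium to a C9 ketone and the oxygen moved from C9 to C7 by oxidative allylic transposition. Last, C1–C10 and C4–C5 are cut in a Diels–Alder disconnection of ring A.
- Enabling feature: ring B (O at C6, CH3 on C8, sp2 C9 next to the methylated quaternary C10, H on C5) is the substitution pattern of 2,6-dimethyl-1,4-benzoquinone. Ring A (C1H2 … C4Me2) is a 1,1-dimethylbutadiene.
- Strengthening: the bare 4-methylpenta-1,3-diene is a poor diene, so its 2-silyloxy analogue from mesityl oxide is used; the extra C2 oxygen is deleted afterwards.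
- Forward order: ring B is bought; ring A closes in step 2; C2 is deoxygenated (steps 5–7); the side chain is joined at C9 (step 14); ring B is adjusted (steps 15–19); C15 is oxidised (steps 20–22).
- Stereochemistry: C10 from the chiral Lewis acid (π-face); C5 by equilibration to the trans-decalin; C6 by α-face hydride; C7 by hydride delivery from the 6β-OH; the 13E alkene by syn-carboalumination.

Key step: step 2

Remark on nomenclature: labdane numbering is used for all bicyclic compounds (C1–C3 ring-A CH2, C4 CMe2, C5/C10 ring fusion, C6–C9 ring B, C11–C16 side chain, C17 on C8, C20 on C10); β is the face of the C10 methyl group.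

Assumption: the (R)-configured oxazaborolidinium salt is taken as the antipode that exposes the quinone face leading to 10β-methyl; the sense should be confirmed on 5 and, if opposite, the (S)-catalyst is used without other change.

Step 1
Reactants: 1 mesityl oxide (4-methylpent-3-en-2-one)
Product: 3 triisopropyl[(4-methylpenta-1,3-dien-2-yl)oxy]silane, via lithium dienolate 2 (not isolated)
Conditions: LDA (commercial solution), THF, −78 °C; TIPSOTf, −78 → 0 °C
Reagents that add atoms: triisopropylsilyl trifluoromethanesulfonate, CC(C)[Si](OS(=O)(=O)C(F)(F)F)(C(C)C)C(C)C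
Why: Kinetic deprotonation of the α′-methyl group gives the cross-conjugated lithium dienolate, which is O-silylated by the silyl triflate (silyl enol ether formation).

Step 2
Reactants: 3 triisopropyl[(4-methylpenta-1,3-dien-2-yl)oxy]silane; 4 2,6-dimethyl-1,4-benzoquinone
Product: 5 cis-fused 2-(triisopropylsilyloxy)-5β-11,12,13,14,15,16-hexanorlabda-2,7-diene-6,9-dione (10β-CH3)
Conditions: (R)-B-(o-tolyl)oxazaborolidinium bistriflimide from α,α-diphenylprolinol (20 mol%), CH2Cl2, −78 → −40 °C
Reagents that add atoms: none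
Why: The cationic boron should bind the C6 carbonyl of 4 (flanked by two vinylic C–H; the C9 carbonyl sits between two methyl-bearing carbons), so that C10 becomes the β-carbon of the activated enone; the silyl enol ether CH2 terminus of 3 bonds there first and the CMe2 terminus closes on C5 in a strongly asynchronous suprafacial [4+2], the 2-silyloxy group raising the diene HOMO, stabilising the developing charge at C2 as an oxocarbenium ion and easing the s-cis penalty of the parent 1,1-dimethyl diene. The closest known reaction type is the oxazaborolidinium-catalysed Diels–Alder reaction of 2-silyloxybuta-1,3-dienes with methyl-substituted 1,4-benzoquinones, together with Lewis-acid cycloadditions of 4-methyl-2-silyloxypenta-1,3-dienes to hindered enones. Ring A is closed as a six-membered carbocycle by the cycloaddition itself (C1–C10 first, then C4–C5, formally a 6-endo closure of the boron enolate onto the silyloxyallyl cation terminus). C10 is set by the catalyst, which shields one π-face of the bound quinone, and C5 arises cis to the C10 methyl by suprafacial addition. The step needs regioselectivity, secured by attack of the nucleophilic CH2 terminus on the β-carbon and by avoiding a quaternary–quaternary bond, and mono-addition, secured because the remaining ene-dione C=C of 5 is more hindered and less electrophilic than the quinone.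

Step 3
Reactants: 5 cis-fused adduct
Product: 6 trans-fused 2-(triisopropylsilyloxy)-5α-11,12,13,14,15,16-hexanorlabda-2,7-diene-6,9-dione
Conditions: DBU (0.2 equiv), CH2Cl2, 0 °C → rt
Reagents that add atoms: none
Why: C5–H is α to C6=O and vinylogously acidified by C9=O, so catalytic base should equilibrate the ring fusion through the dienolate toward the trans-decalin (base-mediated epimerisation); C10 is quaternary and the silyl enol ether is inert to amidine base.

Step 4
Reactants: 6 trans-fused ene-dione
Product: 7 6β-hydroxy-2-(triisopropylsilyloxy)-11,12,13,14,15,16-hexanorlabda-2,7-dien-9-one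
Conditions: NaBH4, CeCl3·7H2O, MeOH/CH2Cl2, −78 °C
Reagents that add atoms: none
Why: Luche 1,2-reduction should take place at the less hindered C6 carbonyl from the α face, the β face being blocked by the syn-axial 4β- and 10β-methyl groups, giving the axial 6β-alcohol; the C9 carbonyl between quaternary C10 and methylated C8 and the silyl enol ether are left.

Step 5
Reactants: 7 6β-hydroxy silyl enol ether
Product: 8 6β-hydroxy-11,12,13,14,15,16-hexanorlabd-7-ene-2,9-dione
Conditions: 48% aq. HF, MeCN, 0 °C
Reagents that add atoms: none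
Why: Fluoride-assisted protodesilylation of the silyl enol ether (protonation at C3, Si–F formation) unveils the C2 ketone without touching the allylic alcohol or the enone.

Step 6
Reactants: 8 hydroxy dione
Product: 9 C2 tosylhydrazone of 8
Conditions: TsNHNH2, EtOH, rt → 40 °C
Reagents that add atoms: p-toluenesulfonyl hydrazide, Cc1ccc(cc1)S(=O)(=O)NN
Why: Hydrazone condensation occurs at the unhindered saturated C2 ketone; the conjugated C9 ketone between C8–CH3 and quaternary C10 should not condense.

Step 7
Reactants: 9 C2 tosylhydrazone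
Product: 11 6β-hydroxy-11,12,13,14,15,16-hexanorlabd-7-en-9-one, via boryl hydrazide 10 (not isolated)
Conditions: catecholborane (2.5 equiv), CHCl3, 0 °C → rt; then NaOAc·3H2O, reflux
Reagents that add atoms: none
Why: Caglioti-type reductive deoxygenation: hydroboration of C=N, then acetate-induced loss of sulfinate and N2 from the diazene leaves CH2 at C2; the s-trans-locked hindered enone is not reduced by catecholborane and the O6 borate is hydrolysed on work-up.

Step 8
Reactants: 11 6β-hydroxy enone
Product: 12 6β-(triethylsilyloxy)-11,12,13,14,15,16-hexanorlabd-7-en-9-one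
Conditions: TESOTf, 2,6-lutidine, CH2Cl2, −78 → 0 °C
Reagents that add atoms: triethylsilyl trifluoromethanesulfonate, CC[Si](CC)(CC)OS(=O)(=O)C(F)(F)F
Why: A silyl triflate with a hindered pyridine base silylates even the syn-diaxially flanked 6β-hydroxyl (silyl ether protection), masking it for the organolithium and chromium(VI) steps.

Step 9
Reactants: 13 but-3-yn-1-ol
Product: 14 tert-butyl(but-3-yn-1-yloxy)dimethylsilane
Conditions: TBSCl, imidazole, CH2Cl2, rt
Reagents that add atoms: tert-butyldimethylsilyl chloride, CC(C)(C)[Si](C)(C)Cl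
Why: Standard silylation of a primary alcohol, needed so that the two chain ends can later be told apart.

Step 10
Reactants: 14 tert-butyl(but-3-yn-1-yloxy)dimethylsilane
Product: 17 (E)-5-(tert-butyldimethylsilyloxy)-3-methylpent-2-en-1-ol, via alkenylalane 15 (not isolated), via lithium alanate 16 (not isolated)
Conditions: AlMe3, Cp2ZrCl2 (0.25 equiv), CH2Cl2, 0 °C → rt; n-BuLi, THF, −78 °C; (CH2O)n, → rt
Reagents that add atoms: trimethylaluminium, C[Al](C)C; paraformaldehyde (formaldehyde), C=O
Why: Negishi zirconium-catalysed carboalumination adds CH3–Al syn across the terminal alkyne with methyl on the internal carbon, and the derived alanate is hydroxymethylated with retention, which fixes the E trisubstituted alkene.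

Step 11
Reactants: 17 (E)-allylic alcohol
Product: 18 tert-butyl{[(3E)-5-(4-methoxybenzyloxy)-3-methylpent-3-en-1-yl]oxy}dimethylsilane
Conditions: NaH, PMBCl, Bu4NI (cat.), THF/DMF, 0 °C → rt
Reagents that add atoms: 4-methoxybenzyl chloride, COc1ccc(CCl)cc1
Why: Williamson etherification of the primary allylic alkoxide; the PMB ether is orthogonal to the silyl groups used later.

Step 12
Reactants: 18 PMB/TBS bis-ether
Product: 19 (E)-5-(4-methoxybenzyloxy)-3-methylpent-3-en-1-ol
Conditions: TBAF, THF, 0 °C → rt
Reagents that add atoms: none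
Why: Fluoride cleaves the primary TBS ether while the PMB ether is inert (desilylation).

Step 13
Reactants: 19 homoallylic alcohol
Product: 20 1-({[(2E)-5-iodo-3-methylpent-2-en-1-yl]oxy}methyl)-4-methoxybenzene
Conditions: I2, PPh3, imidazole, CH2Cl2, 0 °C
Reagents that add atoms: iodine, II
Why: Appel-type iodination (SN2 on the oxyphosphonium salt of a primary alcohol) leaves the alkene geometry untouched.

Step 14
Reactants: 20 homoallylic iodide; 12 6β-(triethylsilyloxy) enone
Product: 22 15-(4-methoxybenzyloxy)-6β-(triethylsilyloxy)labda-7,13E-dien-9-ol, via alkyllithium 21 (not isolated)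
Conditions: 20, t-BuLi (2.1 equiv), Et2O/pentane, −78 °C; then 12, −78 → −20 °C
Reagents that add atoms: none
Why: Iodine–lithium exchange gives the primary alkyllithium, which should add 1,2 to the non-enolisable C9 ketone as with 2,6,6-trisubstituted cyclohexenones, mainly from the α face anti to the C10 methyl; the C9 configuration is erased in step 15.

Step 15
Reactants: 22 tertiary allylic alcohol
Product: 23 15-(4-methoxybenzyloxy)-6β-(triethylsilyloxy)labda-8,13E-dien-7-one
Conditions: PCC, 4 Å MS, CH2Cl2, rt
Reagents that add atoms: pyridinium chlorochromate, [O-][Cr](=O)(=O)Cl.c1cc[nH+]cc1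
Why: Dauben–Babler oxidative transposition: the tertiary allylic chromate ester shifts [3,3] to C7 and is oxidised, moving oxygen from C9 to C7 and the alkene to the tetrasubstituted C8=C9 position; the equatorial C6–H is poorly aligned for enolisation, and the hindered silyl ether, PMB ether and isolated alkene should survive.

Step 16
Reactants: 23 6β-(triethylsilyloxy) 7-ketone
Product: 24 6β-hydroxy-15-(4-methoxybenzyloxy)labda-8,13E-dien-7-one
Conditions: HF·pyridine, THF/pyridine, 0 °C → rt
Reagents that add atoms: none
Why: Buffered fluoride desilylation frees the α-ketol under non-basic conditions that avoid ketol isomerisation; the PMB ether is stable.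

Step 17
Reactants: 24 6β-hydroxy 7-ketone
Product: 25 15-(4-methoxybenzyloxy)labda-8,13E-diene-6β,7α-diol
Conditions: Me4NBH(OAc)3, MeCN/AcOH (1:1), −20 → 0 °C
Reagents that add atoms: none
Why: Hydroxyl-directed reduction of Saksena–Evans type: the axial 6β-hydroxyl exchanges onto boron and delivers hydride to the β face of the C7 carbonyl, which should give the 7α-alcohol and hence the trans-diaxial diol.

Step 18
Reactants: 25 6β,7α-diol
Product: 26 6β-hydroxy-15-(4-methoxybenzyloxy)labda-8,13E-dien-7α-yl 3-methylbutanoate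
Conditions: isovaleric anhydride (1.2 equiv), DMAP (cat.), pyridine, CH2Cl2, 0 °C
Reagents that add atoms: 3-methylbutanoic anhydride, CC(C)CC(=O)OC(=O)CC(C)C
Why: DMAP-catalysed (Steglich-type) acylation should select the allylic 7α-hydroxyl because the 6β-hydroxyl is syn-diaxial to the C4 and C10 methyl groups.

Step 19
Reactants: 26 7α-isovalerate
Product: 27 6β-acetoxy-15-(4-methoxybenzyloxy)labda-8,13E-dien-7α-yl 3-methylbutanoate
Conditions: Ac2O, DMAP, pyridine, 50 °C
Reagents that add atoms: acetic anhydride, CC(=O)OC(C)=O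
Why: Forcing DMAP-catalysed acetylation of the hindered axial 6β-hydroxyl; the trans-diaxial arrangement precludes acyl migration.

Step 20
Reactants: 27 diester PMB ether
Product: 28 6β-acetoxy-15-hydroxylabda-8,13E-dien-7α-yl 3-methylbutanoate
Conditions: DDQ, CH2Cl2/pH 7 buffer, 0 °C
Reagents that add atoms: none
Why: Oxidative PMB ether cleavage (benzylic hydride abstraction, hemiacetal hydrolysis) leaves esters and alkenes untouched.

Step 21
Reactants: 28 allylic alcohol
Product: 29 6β-acetoxy-15-oxolabda-8,13E-dien-7α-yl 3-methylbutanoate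
Conditions: MnO2, CH2Cl2, rt
Reagents that add atoms: none
Why: Manganese dioxide oxidation of the primary allylic alcohol gives the enal with retention of the E geometry.

Step 22
Reactants: 29 enal
Product: 30 6β-acetoxy-7α-(3-methylbutanoyloxy)labda-8,13E-dien-15-oic acid
Conditions: NaClO2, NaH2PO4, 2-methylbut-2-ene, t-BuOH/H2O, rt
Reagents that add atoms: sodium chlorite, [Na+].[O-]Cl=O
Why: Pinnick oxidation converts the enal into the acid, with the alkene scavenger protecting the C=C bonds; esters and stereocentres are unaffected.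

**Compound list**

1 | 4-methylpent-3-en-2-one (mesityl oxide) | CC(=O)C=C(C)C | starting material
2 | lithium 4-methylpenta-1,3-dien-2-olate (not isolated) | [Li+].[O-]C(=C)C=C(C)C | intermediate
3 | triisopropyl[(4-methylpenta-1,3-dien-2-yl)oxy]silane | C=C(O[Si](C(C)C)(C(C)C)C(C)C)C=C(C)C | intermediate
4 | 2,6-dimethyl-1,4-benzoquinone | CC1=CC(=O)C=C(C)C1=O | starting material
5 | cis-fused 2-(triisopropylsilyloxy)-5β-11,12,13,14,15,16-hexanorlabda-2,7-diene-6,9-dione | O=C1C=C(C)C(=O)[C@@]2(C)CC(O[Si](C(C)C)(C(C)C)C(C)C)=CC(C)(C)[C@@H]12 | intermediate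
6 | trans-fused 2-(triisopropylsilyloxy)-5α-11,12,13,14,15,16-hexanorlabda-2,7-diene-6,9-dione | O=C1C=C(C)C(=O)[C@@]2(C)CC(O[Si](C(C)C)(C(C)C)C(C)C)=CC(C)(C)[C@H]12 | intermediate
7 | 6β-hydroxy-2-(triisopropylsilyloxy)-11,12,13,14,15,16-hexanorlabda-2,7-dien-9-one | O[C@@H]1C=C(C)C(=O)[C@@]2(C)CC(O[Si](C(C)C)(C(C)C)C(C)C)=CC(C)(C)[C@H]12 | intermediate
8 | 6β-hydroxy-11,12,13,14,15,16-hexanorlabd-7-ene-2,9-dione | O[C@@H]1C=C(C)C(=O)[C@@]2(C)CC(=O)CC(C)(C)[C@H]12 | intermediate
9 | C2 p-toluenesulfonylhydrazone of 8 | O[C@@H]1C=C(C)C(=O)[C@@]2(C)CC(=NNS(=O)(=O)c3ccc(C)cc3)CC(C)(C)[C@H]12 | intermediate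
10 | N-catecholboryl tosylhydrazide at C2 with O6 catecholborate (C2 epimers; not isolated) | c1ccc2OB(Oc2c1)O[C@@H]3C=C(C)C(=O)[C@@]4(C)CC(N(B5Oc6ccccc6O5)NS(=O)(=O)c7ccc(C)cc7)CC(C)(C)[C@H]34 | intermediate
11 | 6β-hydroxy-11,12,13,14,15,16-hexanorlabd-7-en-9-one | O[C@@H]1C=C(C)C(=O)[C@@]2(C)CCCC(C)(C)[C@H]12 | intermediate
12 | 6β-(triethylsilyloxy)-11,12,13,14,15,16-hexanorlabd-7-en-9-one | CC[Si](CC)(CC)O[C@@H]1C=C(C)C(=O)[C@@]2(C)CCCC(C)(C)[C@H]12 | intermediate
13 | but-3-yn-1-ol | C#CCCO | starting material
14 | tert-butyl(but-3-yn-1-yloxy)dimethylsilane | C#CCCO[Si](C)(C)C(C)(C)C | intermediate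
15 | [(1E)-4-(tert-butyldimethylsilyloxy)-2-methylbut-1-en-1-yl]dimethylalane (not isolated) | C[Al](C)/C=C(C)/CCO[Si](C)(C)C(C)(C)C | intermediate
16 | lithium butyl[(1E)-4-(tert-butyldimethylsilyloxy)-2-methylbut-1-en-1-yl]dimethylalanate (not isolated) | [Li+].CCCC[Al-](C)(C)/C=C(C)/CCO[Si](C)(C)C(C)(C)C | intermediate
17 | (E)-5-(tert-butyldimethylsilyloxy)-3-methylpent-2-en-1-ol | OC/C=C(C)/CCO[Si](C)(C)C(C)(C)C | intermediate
18 | tert-butyl{[(3E)-5-(4-methoxybenzyloxy)-3-methylpent-3-en-1-yl]oxy}dimethylsilane | COc1ccc(COC/C=C(C)/CCO[Si](C)(C)C(C)(C)C)cc1 | intermediate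
19 | (E)-5-(4-methoxybenzyloxy)-3-methylpent-3-en-1-ol | COc1ccc(COC/C=C(C)/CCO)cc1 | intermediate
20 | 1-({[(2E)-5-iodo-3-methylpent-2-en-1-yl]oxy}methyl)-4-methoxybenzene | COc1ccc(COC/C=C(C)/CCI)cc1 | intermediate
21 | [(3E)-5-(4-methoxybenzyloxy)-3-methylpent-3-en-1-yl]lithium (not isolated) | [Li]CC/C(C)=C/COCc1ccc(OC)cc1 | intermediate
22 | 15-(4-methoxybenzyloxy)-6β-(triethylsilyloxy)labda-7,13E-dien-9-ol (9β-OH drawn as the expected major epimer; either epimer serves) | CC[Si](CC)(CC)O[C@@H]1C=C(C)[C@@](O)(CC/C(C)=C/COCc3ccc(OC)cc3)[C@@]2(C)CCCC(C)(C)[C@H]12 | intermediate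
23 | 15-(4-methoxybenzyloxy)-6β-(triethylsilyloxy)labda-8,13E-dien-7-one | CC[Si](CC)(CC)O[C@@H]1C(=O)C(C)=C(CC/C(C)=C/COCc3ccc(OC)cc3)[C@@]2(C)CCCC(C)(C)[C@H]12 | intermediate
24 | 6β-hydroxy-15-(4-methoxybenzyloxy)labda-8,13E-dien-7-one | O[C@@H]1C(=O)C(C)=C(CC/C(C)=C/COCc3ccc(OC)cc3)[C@@]2(C)CCCC(C)(C)[C@H]12 | intermediate
25 | 15-(4-methoxybenzyloxy)labda-8,13E-diene-6β,7α-diol | O[C@@H]1[C@@H](O)C(C)=C(CC/C(C)=C/COCc3ccc(OC)cc3)[C@@]2(C)CCCC(C)(C)[C@H]12 | intermediate
26 | 6β-hydroxy-15-(4-methoxybenzyloxy)labda-8,13E-dien-7α-yl 3-methylbutanoate | O[C@@H]1[C@@H](OC(=O)CC(C)C)C(C)=C(CC/C(C)=C/COCc3ccc(OC)cc3)[C@@]2(C)CCCC(C)(C)[C@H]12 | intermediate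
27 | 6β-acetoxy-15-(4-methoxybenzyloxy)labda-8,13E-dien-7α-yl 3-methylbutanoate | CC(=O)O[C@@H]1[C@@H](OC(=O)CC(C)C)C(C)=C(CC/C(C)=C/COCc3ccc(OC)cc3)[C@@]2(C)CCCC(C)(C)[C@H]12 | intermediate
28 | 6β-acetoxy-15-hydroxylabda-8,13E-dien-7α-yl 3-methylbutanoate | CC(=O)O[C@@H]1[C@@H](OC(=O)CC(C)C)C(C)=C(CC/C(C)=C/CO)[C@@]2(C)CCCC(C)(C)[C@H]12 | intermediate
29 | 6β-acetoxy-15-oxolabda-8,13E-dien-7α-yl 3-methylbutanoate | CC(=O)O[C@@H]1[C@@H](OC(=O)CC(C)C)C(C)=C(CC/C(C)=C/C=O)[C@@]2(C)CCCC(C)(C)[C@H]12 | intermediate
30 | 6β-acetoxy-7α-(3-methylbutanoyloxy)labda-8,13E-dien-15-oic acid (CNP0328312.2) | CC(=O)O[C@@H]1[C@@H](OC(=O)CC(C)C)C(C)=C(CC/C(C)=C/C(=O)O)[C@@]2(C)CCCC(C)(C)[C@H]12 | target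

**Step count and risks**

Total step count: 22. Longest linear sequence: 17 steps (steps 1–8 and 14–22, from mesityl oxide); the side-chain branch (steps 9–13) joins at step 14.

Steps most likely to fail:

1. Step 2 (key cycloaddition). The hindered CMe2 terminus may fail to close on C5 within the catalyst-bound ion pair, so that the reaction stalls, or the catalyst may discriminate the two quinone faces poorly with this bulkier diene. The fallback sets out from 3 and 4. The cycloaddition is driven instead by an achiral mixed aluminium Lewis acid (AlBr3/AlMe3, toluene/CH2Cl2, low temperature), a system of the kind used to force 4-methyl-2-silyloxypenta-1,3-dienes onto hindered enones. This gives the adduct as a racemate, that is 5 together with its mirror image ent-5 F1. The enantiomers are separated by preparative chromatography on a chiral stationary phase, and the route is rejoined at 5.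

2. Step 3 (ring-fusion epimerisation). Thermodynamic bias may be insufficient: both ring fusions carry one syn-axial methyl interaction, so equilibration may leave much of the cis isomer. The fallback sets out from 5 and replaces thermodynamic by kinetic control. KHMDS in THF at −78 °C removes the C5 proton to give the potassium dienolate F2. Inverse quench into AcOH/THF at −78 °C should protonate C5 from the α face, anti to the C10 methyl, which returns the route at 6.

3. Step 17 (directed reduction at C7). Exchange of the hindered 6β-hydroxyl onto boron may be slow, so that undirected α-face attack gives the 7β-alcohol, or the free α-ketol may isomerise. The fallback sets out from 23, before the silyl group is removed. Luche reduction (NaBH4, CeCl3·7H2O, MeOH, −78 °C), with hydride arriving anti to the axial 6β-silyloxy group, should give the 7β-allylic alcohol F3. Mitsunobu esterification with 3-methylbutanoic acid (DIAD, PPh3, toluene, 0 °C → rt) inverts C7 to the 7α-isovalerate silyl ether F4. HF·pyridine then removes the triethylsilyl group and the route is rejoined at 26.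

**Further compounds**

F1 | step 2 | ent-5, mirror image of the cis-fused adduct | O=C1C=C(C)C(=O)[C@]2(C)CC(O[Si](C(C)C)(C(C)C)C(C)C)=CC(C)(C)[C@H]12
F2 | step 3 | potassium C5(6)-dienolate of 5 | [K+].[O-]C1=C2C(C)(C)C=C(O[Si](C(C)C)(C(C)C)C(C)C)C[C@]2(C)C(=O)C(C)=C1
F3 | step 17 | 15-(4-methoxybenzyloxy)-6β-(triethylsilyloxy)labda-8,13E-dien-7β-ol | CC[Si](CC)(CC)O[C@@H]1[C@H](O)C(C)=C(CC/C(C)=C/COCc3ccc(OC)cc3)[C@@]2(C)CCCC(C)(C)[C@H]12
F4 | step 17 | 15-(4-methoxybenzyloxy)-6β-(triethylsilyloxy)labda-8,13E-dien-7α-yl 3-methylbutanoate | CC[Si](CC)(CC)O[C@@H]1[C@@H](OC(=O)CC(C)C)C(C)=C(CC/C(C)=C/COCc3ccc(OC)cc3)[C@@]2(C)CCCC(C)(C)[C@H]12
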